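The route rests on disconnecting C3–C4 of the chroman-4-one, the bond between the acyl carbon on ring A and the carbon that carries ring B. The feature exploited is the aryl ketone C4 next to C3, which lies one CH2 (C2) from the phenol oxygen O1: with a hydroxyl added at C3 this is a benzoin. In the key step an N-heterocyclic carbene turns the ring A aldehyde into an acyl anion equivalent that adds to a ring B aryl ketone tethered through O1–C2, closing the pyranone ring in one operation. The precursor is a salicylaldehyde phenacyl ether. Dehydration, asymmetric transfer hydrogenation with dynamic kinetic resolution and reoxidation then set (S)-C3.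

Key step: step 10

Remark on the chemistry: C3 of the target is (S) (priorities C4 > C2 > C1′ > H); this α-aryl ketone centre epimerises easily under base, so it is set late and then handled only under neutral or mildly acidic conditions.
Abbreviations: MOM = methoxymethyl; prenyl = 3-methylbut-2-en-1-yl.

Step 1
Reactants: 1 2,4,6-trihydroxybenzaldehyde
Product: 2 2-hydroxy-4,6-bis(MOM-oxy)benzaldehyde
Conditions: MOMCl (2.1 equiv), i-Pr2NEt, CH2Cl2, 0 °C to rt
Reagents that add atoms: chloromethyl methyl ether (MOMCl), COCCl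
Why: Base-mediated O-alkylation (Williamson-type) should stop at the 4,6-bis-ether because the last ortho-hydroxyl is tied up in a hydrogen bond to the formyl group and is the least nucleophilic.

Step 2
Reactants: 2 2-hydroxy-4,6-bis(MOM-oxy)benzaldehyde
Product: 3 2,4-bis(MOM-oxy)-6-(prenyloxy)benzaldehyde
Conditions: prenyl bromide, K2CO3, DMF, 50 °C
Reagents that add atoms: 1-bromo-3-methylbut-2-ene (prenyl bromide), CC(C)=CCBr
Why: Williamson ether synthesis: under carbonate the chelated phenol is ionised and attacks the primary allylic bromide by SN2 to give the O-prenyl ether that later delivers the prenyl group to carbon.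

Step 3
Reactants: 3 2,4-bis(MOM-oxy)-6-(prenyloxy)benzaldehyde
Product: 6 6-hydroxy-2,4-bis(MOM-oxy)-3-prenylbenzaldehyde, via ortho-dienone 4 (not isolated), via para-dienone 5 (not isolated)
Conditions: PhNEt2, 200 °C
Reagents that add atoms: none
Why: Tandem aromatic Claisen/Cope rearrangement (para-Claisen): the [3,3] shift to the only free ortho carbon gives 4 with a crowded 1,1-dimethylallyl group, a second [3,3] shift moves it as a normal prenyl group to the para carbon between the two MOM ethers (5), and enolisation gives 6, so the prenyl group ends at the future C6 and the freed phenol is the future O1.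

Step 4
Reactants: 7 3-bromo-4,5-dihydroxybenzaldehyde
Product: 8 3-bromo-5-hydroxy-4-methoxybenzaldehyde
Conditions: MeI (1.05 equiv), Li2CO3, DMF, 40 °C
Reagents that add atoms: iodomethane, CI
Why: Williamson methylation: the weak base should ionise only the more acidic hydroxyl para to the formyl group, so the methyl group goes to O4 and the meta hydroxyl stays free.

Step 5
Reactants: 8 3-bromo-5-hydroxy-4-methoxybenzaldehyde
Product: 9 3-bromo-4-methoxy-5-(MOM-oxy)benzaldehyde
Conditions: MOMCl, i-Pr2NEt, CH2Cl2, 0 °C to rt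
Reagents that add atoms: chloromethyl methyl ether (MOMCl), COCCl
Why: Standard MOM protection of the remaining phenol (O-alkylation), chosen so that all three phenol protecting groups are of one kind and leave together in step 14.

Step 6
Reactants: 9 3-bromo-4-methoxy-5-(MOM-oxy)benzaldehyde
Product: 10 4-methoxy-3-(MOM-oxy)-5-prenylbenzaldehyde
Conditions: Bu3Sn(CH2CH=CMe2), Pd(PPh3)4 (5 mol%), DMF, 100 °C
Reagents that add atoms: tributyl(3-methylbut-2-en-1-yl)stannane, CCCC[Sn](CCCC)(CCCC)CC=C(C)C
Why: Stille cross-coupling of the aryl bromide with the prenylstannane: the allyl palladium intermediate should reductively eliminate at its unhindered primary terminus to give the linear prenyl arene, with the aldehyde and the acetal inert.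

Step 7
Reactants: 10 4-methoxy-3-(MOM-oxy)-5-prenylbenzaldehyde
Product: 11 rac-2-[4-methoxy-3-(MOM-oxy)-5-prenylphenyl]oxirane
Conditions: Me3S+ I−, NaH, DMSO/THF, 0 °C to rt
Reagents that add atoms: trimethylsulfonium iodide, C[S+](C)C.[I-]
Why: Corey–Chaykovsky epoxidation: methylene transfer from the sulfonium ylide to the aldehyde gives the terminal aryl oxirane without touching the prenyl alkene; the new centre is racemic and is removed in step 9.

Step 8
Reactants: 6 6-hydroxy-2,4-bis(MOM-oxy)-3-prenylbenzaldehyde; 11 rac-2-[4-methoxy-3-(MOM-oxy)-5-prenylphenyl]oxirane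
Product: 12 rac-6-{2-hydroxy-2-[4-methoxy-3-(MOM-oxy)-5-prenylphenyl]ethoxy}-2,4-bis(MOM-oxy)-3-prenylbenzaldehyde
Conditions: Cs2CO3 (0.3 equiv), DMF, 80 °C
Reagents that add atoms: none
Why: Base-catalysed epoxide opening: the phenoxide of 6 attacks the unhindered terminal carbon of 11 by SN2, which joins the fragments through the future O1–C2 bond and leaves a racemic benzylic alcohol that is oxidised next.

Step 9
Reactants: 12 rac-hydroxy ether aldehyde
Product: 13 6-{2-[4-methoxy-3-(MOM-oxy)-5-prenylphenyl]-2-oxoethoxy}-2,4-bis(MOM-oxy)-3-prenylbenzaldehyde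
Conditions: Dess–Martin periodinane, CH2Cl2, 0 °C to rt
Reagents that add atoms: none
Why: Dess–Martin oxidation turns the secondary benzylic alcohol into the aryl ketone under non-basic conditions, so the aldehyde, the acetals and the prenyl groups survive and the base-sensitive keto aldehyde does not undergo aldol condensation.

Step 10
Reactants: 13 keto aldehyde (salicylaldehyde phenacyl ether)
Product: 15 rac-3-hydroxy-5,7-bis(MOM-oxy)-3-[4-methoxy-3-(MOM-oxy)-5-prenylphenyl]-6-prenylchroman-4-one, via Breslow enaminol 14 (not isolated)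
Conditions: 2-(pentafluorophenyl)-6,7-dihydro-5H-pyrrolo[2,1-c][1,2,4]triazol-2-ium tetrafluoroborate (15 mol%), i-Pr2NEt (12 mol%), toluene, rt to 40 °C
Reagents that add atoms: none
Why: The carbene freed from the triazolium salt adds to the formyl group of 13 and proton transfer gives Breslow enaminol 14, an acyl anion equivalent at the future C4 that attacks the tethered aryl ketone carbon (future C3); proton transfer and loss of the carbene then release α-ketol 15, an intramolecular crossed aldehyde–ketone benzoin reaction whose closest known counterpart is the carbene-catalysed cyclisation of 2-(2-oxo-2-arylethoxy)benzaldehydes to 3-aryl-3-hydroxychroman-4-ones. The pyranone ring closes in the 6-exo-trig mode. The tertiary carbinol centre formed at C3 is deliberately left uncontrolled (achiral carbene, racemate), because step 11 removes it and step 12 sets C3. The step needs chemoselectivity for acyl anion addition over the base-induced aldol cyclisation of the aryloxymethyl ketone onto the aldehyde (benzofuran formation) and over intermolecular benzoin coupling: only the aldehyde can form the enaminol, the ketone is activated by its α-aryloxy group and sits six atoms away, and the amine is kept below the amount of azolium salt so that no free base remains. Because the aldehyde is electron-rich and flanked by two ortho oxygens, the acidic N-pentafluorophenyl triazolium and gentle warming are used to keep carbene addition going.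

Step 11
Reactants: 15 rac-3-hydroxyisoflavanone
Product: 16 5,7-bis(MOM-oxy)-3-[4-methoxy-3-(MOM-oxy)-5-prenylphenyl]-6-prenyl-4H-chromen-4-one
Conditions: Burgess reagent (MeO2CN−SO2N+Et3), THF, 50 °C
Reagents that add atoms: none
Why: Burgess dehydration: thermal syn-elimination of the activated tertiary hydroxyl with a hydrogen of C2 should give the conjugated chromen-4-one under neutral conditions that spare the acetals and prenyl groups, and it removes the racemic C3 centre.

Step 12
Reactants: 16 protected isoflavone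
Product: 18 cis-(3S,4S)-5,7-bis(MOM-oxy)-3-[4-methoxy-3-(MOM-oxy)-5-prenylphenyl]-6-prenylchroman-4-ol, via isoflavanone 17 (not isolated)
Conditions: RuCl[(S,S)-TsDPEN](p-cymene) (2 mol%), HCO2H/Et3N (1:1), EtOAc, 40 °C
Reagents that add atoms: none
Why: Noyori-type asymmetric transfer hydrogenation with dynamic kinetic resolution: conjugate hydride transfer to C2 gives isoflavanone 17, whose C3 epimerises through the enol in the amine-containing medium, while the (S,S)-ligated catalyst, which reduces ring-fused aryl ketones to (S)-carbinols, delivers hydride to C4 fastest in (3S)-17 anti to the 3-aryl group, so the cis (3S,4S) alcohol should accumulate; the prenyl alkenes are not reduced.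

Step 13
Reactants: 18 cis-(3S,4S)-chromanol
Product: 19 (3S)-5,7-bis(MOM-oxy)-3-[4-methoxy-3-(MOM-oxy)-5-prenylphenyl]-6-prenylchroman-4-one
Conditions: Dess–Martin periodinane, NaHCO3, CH2Cl2, 0 °C
Reagents that add atoms: none
Why: Dess–Martin oxidation returns C4 to the ketone under buffered, non-enolising conditions, so the (S) configuration set at C3 in step 12 should be retained.

Step 14
Reactants: 19 (3S)-tris-MOM isoflavanone
Product: 20 (3S)-5,7-dihydroxy-3-(3-hydroxy-4-methoxy-5-prenylphenyl)-6-prenylchroman-4-one (target, CNP0327275.1)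
Conditions: HCl (3 M aq), MeOH, rt
Reagents that add atoms: none
Why: Acid-catalysed acetal cleavage (transacetalisation to methanol) removes the three MOM groups, the one at O5 fastest because of the neighbouring carbonyl, and dilute acid at room temperature should be too mild for ketone enolisation at C3 or for cyclisation of a prenyl group onto a neighbouring phenol.

Compound list
1 | 2,4,6-trihydroxybenzaldehyde | O=Cc1c(O)cc(O)cc1O | starting material
2 | 2-hydroxy-4,6-bis(methoxymethoxy)benzaldehyde | O=Cc1c(O)cc(OCOC)cc1OCOC | intermediate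
3 | 2,4-bis(methoxymethoxy)-6-[(3-methylbut-2-en-1-yl)oxy]benzaldehyde | O=Cc1c(OCC=C(C)C)cc(OCOC)cc1OCOC | intermediate
4 | 2,4-bis(methoxymethoxy)-5-(2-methylbut-3-en-2-yl)-6-oxocyclohexa-1,3-diene-1-carbaldehyde (ortho-dienone, racemic) | O=CC1=C(OCOC)C=C(OCOC)C(C(C)(C)C=C)C1=O | intermediate
5 | 2,4-bis(methoxymethoxy)-3-(3-methylbut-2-en-1-yl)-6-oxocyclohexa-1,4-diene-1-carbaldehyde (para-dienone) | O=CC1=C(OCOC)C(CC=C(C)C)C(OCOC)=CC1=O | intermediate
6 | 6-hydroxy-2,4-bis(methoxymethoxy)-3-(3-methylbut-2-en-1-yl)benzaldehyde | O=Cc1c(O)cc(OCOC)c(CC=C(C)C)c1OCOC | intermediate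
7 | 3-bromo-4,5-dihydroxybenzaldehyde | O=Cc1cc(O)c(O)c(Br)c1 | starting material
8 | 3-bromo-5-hydroxy-4-methoxybenzaldehyde | COc1c(O)cc(C=O)cc1Br | intermediate
9 | 3-bromo-4-methoxy-5-(methoxymethoxy)benzaldehyde | COCOc1cc(C=O)cc(Br)c1OC | intermediate
10 | 4-methoxy-3-(methoxymethoxy)-5-(3-methylbut-2-en-1-yl)benzaldehyde | COCOc1cc(C=O)cc(CC=C(C)C)c1OC | intermediate
11 | rac-2-[4-methoxy-3-(methoxymethoxy)-5-(3-methylbut-2-en-1-yl)phenyl]oxirane | COCOc1cc(C2CO2)cc(CC=C(C)C)c1OC | intermediate
12 | rac-6-{2-hydroxy-2-[4-methoxy-3-(methoxymethoxy)-5-(3-methylbut-2-en-1-yl)phenyl]ethoxy}-2,4-bis(methoxymethoxy)-3-(3-methylbut-2-en-1-yl)benzaldehyde | O=Cc1c(OCC(O)c2cc(OCOC)c(OC)c(CC=C(C)C)c2)cc(OCOC)c(CC=C(C)C)c1OCOC | intermediate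
13 | 6-{2-[4-methoxy-3-(methoxymethoxy)-5-(3-methylbut-2-en-1-yl)phenyl]-2-oxoethoxy}-2,4-bis(methoxymethoxy)-3-(3-methylbut-2-en-1-yl)benzaldehyde | O=Cc1c(OCC(=O)c2cc(OCOC)c(OC)c(CC=C(C)C)c2)cc(OCOC)c(CC=C(C)C)c1OCOC | intermediate
14 | Breslow enaminol: adduct of the formyl carbon of 13 with 2-(pentafluorophenyl)-6,7-dihydro-5H-pyrrolo[2,1-c][1,2,4]triazol-3-ylidene, C(OH)=C(carbene carbon) | OC(=C1N(c2c(F)c(F)c(F)c(F)c2F)N=C2CCCN12)c1c(OCC(=O)c2cc(OCOC)c(OC)c(CC=C(C)C)c2)cc(OCOC)c(CC=C(C)C)c1OCOC | intermediate
15 | rac-3-hydroxy-5,7-bis(methoxymethoxy)-3-[4-methoxy-3-(methoxymethoxy)-5-(3-methylbut-2-en-1-yl)phenyl]-6-(3-methylbut-2-en-1-yl)chroman-4-one | COCOc1cc2OCC(O)(c3cc(OCOC)c(OC)c(CC=C(C)C)c3)C(=O)c2c(OCOC)c1CC=C(C)C | intermediate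
16 | 5,7-bis(methoxymethoxy)-3-[4-methoxy-3-(methoxymethoxy)-5-(3-methylbut-2-en-1-yl)phenyl]-6-(3-methylbut-2-en-1-yl)-4H-chromen-4-one | COCOc1cc2occ(-c3cc(OCOC)c(OC)c(CC=C(C)C)c3)c(=O)c2c(OCOC)c1CC=C(C)C | intermediate
17 | rac-5,7-bis(methoxymethoxy)-3-[4-methoxy-3-(methoxymethoxy)-5-(3-methylbut-2-en-1-yl)phenyl]-6-(3-methylbut-2-en-1-yl)chroman-4-one (C3 epimerising) | COCOc1cc2OCC(c3cc(OCOC)c(OC)c(CC=C(C)C)c3)C(=O)c2c(OCOC)c1CC=C(C)C | intermediate
18 | (3S,4S)-5,7-bis(methoxymethoxy)-3-[4-methoxy-3-(methoxymethoxy)-5-(3-methylbut-2-en-1-yl)phenyl]-6-(3-methylbut-2-en-1-yl)chroman-4-ol (3,4-cis) | COc1c(OCOC)cc([C@H]2COc3cc(OCOC)c(CC=C(C)C)c(OCOC)c3[C@H]2O)cc1CC=C(C)C | intermediate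
19 | (3S)-5,7-bis(methoxymethoxy)-3-[4-methoxy-3-(methoxymethoxy)-5-(3-methylbut-2-en-1-yl)phenyl]-6-(3-methylbut-2-en-1-yl)chroman-4-one | COc1c(OCOC)cc([C@H]2COc3cc(OCOC)c(CC=C(C)C)c(OCOC)c3C2=O)cc1CC=C(C)C | intermediate
20 | (3S)-5,7-dihydroxy-3-[3-hydroxy-4-methoxy-5-(3-methylbut-2-en-1-yl)phenyl]-6-(3-methylbut-2-en-1-yl)chroman-4-one | COc1c(O)cc([C@H]2COc3cc(O)c(CC=C(C)C)c(O)c3C2=O)cc1CC=C(C)C | target

Total step count: 14. Longest linear sequence: 11 steps (steps 4–14, from 7); the ring A branch (steps 1–3) joins at step 8.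

Steps most likely to fail

Step 10 (key step). What may go wrong: base-induced aldol cyclisation of the aryloxymethyl ketone onto the aldehyde, leading towards a benzofuran, may outrun carbene addition to the hindered, electron-rich aldehyde. Fallback: set out from alcohol 12 and close the same C3–C4 bond by substitution instead of carbonyl addition. SOCl2 and pyridine in CH2Cl2 at 0 °C would convert 12 into rac-6-{2-chloro-2-[4-methoxy-3-(MOM-oxy)-5-prenylphenyl]ethoxy}-2,4-bis(MOM-oxy)-3-prenylbenzaldehyde F1. A thiazolium-derived carbene (3-benzyl-5-(2-hydroxyethyl)-4-methylthiazolium chloride, DBU, dioxane, 60 °C) would then let the acyl anion equivalent displace the benzylic chloride intramolecularly (6-exo-tet). This would give racemic isoflavanone 17, here isolated, which is a direct substrate for the conditions of step 12; the route comes back at 18 and steps 9–11 are bypassed.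

Step 12. What may go wrong: hydride delivery to the C4 carbonyl, shielded by the O5 acetal, may be slow or poorly face-selective, and the electron-rich benzylic carbinol may ionise in the formate medium. Fallback: set out from isoflavone 16 and set C3 by enantioselective protonation. Conjugate reduction with LiBH(s-Bu)3 in THF at −78 °C and trapping of the enolate with Me3SiCl would give the trimethylsilyl enol ether F2. A chiral BINOL-derived N-triflyl thiophosphoramide (catalytic) with phenol as stoichiometric proton source in toluene at rt would then protonate C3 enantioselectively, the catalyst enantiomer being chosen for the (S) product. The route comes back at 19; 18 and step 13 are bypassed.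

Step 14. What may go wrong: acid-catalysed enolisation during acetal cleavage may erode the C3 configuration, and a prenyl group may cyclise onto a freed phenol. Fallback: set out from isoflavone 16, where no stereocentre is at risk, and exchange the acetals for silyl ethers. HCl in MeOH at 50 °C would give the triphenol isoflavone F3, and TBSOTf with 2,6-lutidine in CH2Cl2 its tris(tert-butyldimethylsilyl) ether F4. The conditions of steps 12 and 13 would then give the cis-(3S,4S) chromanol F5 and the (S)-chromanone F6. Et3N·3HF in THF at 0 °C would remove the silyl groups without acid or base strong enough to enolise C3, and the route comes back at 20.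

Further compounds
F1 | step 10 | rac-6-{2-chloro-2-[4-methoxy-3-(methoxymethoxy)-5-(3-methylbut-2-en-1-yl)phenyl]ethoxy}-2,4-bis(methoxymethoxy)-3-(3-methylbut-2-en-1-yl)benzaldehyde | O=Cc1c(OCC(Cl)c2cc(OCOC)c(OC)c(CC=C(C)C)c2)cc(OCOC)c(CC=C(C)C)c1OCOC
F2 | step 12 | {[5,7-bis(methoxymethoxy)-3-[4-methoxy-3-(methoxymethoxy)-5-(3-methylbut-2-en-1-yl)phenyl]-6-(3-methylbut-2-en-1-yl)-2H-chromen-4-yl]oxy}trimethylsilane | COCOc1cc2OCC(c3cc(OCOC)c(OC)c(CC=C(C)C)c3)=C(O[Si](C)(C)C)c2c(OCOC)c1CC=C(C)C
F3 | step 14 | 5,7-dihydroxy-3-[3-hydroxy-4-methoxy-5-(3-methylbut-2-en-1-yl)phenyl]-6-(3-methylbut-2-en-1-yl)-4H-chromen-4-one | COc1c(O)cc(-c2coc3cc(O)c(CC=C(C)C)c(O)c3c2=O)cc1CC=C(C)C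
F4 | step 14 | 5,7-bis(tert-butyldimethylsilyloxy)-3-[3-(tert-butyldimethylsilyloxy)-4-methoxy-5-(3-methylbut-2-en-1-yl)phenyl]-6-(3-methylbut-2-en-1-yl)-4H-chromen-4-one | COc1c(O[Si](C)(C)C(C)(C)C)cc(-c2coc3cc(O[Si](C)(C)C(C)(C)C)c(CC=C(C)C)c(O[Si](C)(C)C(C)(C)C)c3c2=O)cc1CC=C(C)C
F5 | step 14 | (3S,4S)-5,7-bis(tert-butyldimethylsilyloxy)-3-[3-(tert-butyldimethylsilyloxy)-4-methoxy-5-(3-methylbut-2-en-1-yl)phenyl]-6-(3-methylbut-2-en-1-yl)chroman-4-ol | COc1c(O[Si](C)(C)C(C)(C)C)cc([C@H]2COc3cc(O[Si](C)(C)C(C)(C)C)c(CC=C(C)C)c(O[Si](C)(C)C(C)(C)C)c3[C@H]2O)cc1CC=C(C)C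
F6 | step 14 | (3S)-5,7-bis(tert-butyldimethylsilyloxy)-3-[3-(tert-butyldimethylsilyloxy)-4-methoxy-5-(3-methylbut-2-en-1-yl)phenyl]-6-(3-methylbut-2-en-1-yl)chroman-4-one | COc1c(O[Si](C)(C)C(C)(C)C)cc([C@H]2COc3cc(O[Si](C)(C)C(C)(C)C)c(CC=C(C)C)c(O[Si](C)(C)C(C)(C)C)c3C2=O)cc1CC=C(C)C
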